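**Retrosynthetic overview**

Ring numbering used below: C1 ketone carbon, C2 the N-bearing carbon, C3 the vinylic CH, C4 the carbinol carbon, C5/C6 the epoxide carbons; C1′ is the first carbon of the triene chain.
Last disconnections: C2′–C3′ (Stille union of a C4-stannylvinyl epoxyquinol with a bromodienamide of the aminocyclopentenone), the oxirane (OH-directed epoxidation of a p-quinol) and C2=C3 (loss of HNO2 from a β-nitro ketone).
Key disconnection: C1–C2 and C3–C4 by an asymmetric [4+2] of 3-hydroxy-2-pyrone (C4–C5–C6–C1, C1′ and both oxygens) with a β-amido nitroalkene (C2–C3, N already carrying the complete upper acyl chain); it also sets C4 and leaves C5=C6 for the oxirane.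
Enabling feature: C4 carries O and C1′ and C1 carries O at the opposite ring position, so an O(C1)–C1′ lactone bond (absent from the target, cut again by reduction) turns these four ring carbons into a pyrone diene; the C1 carbonyl next to C2–H later lets the activating nitro group on C3 leave as nitrite.
Ring order: carbocycle first (as a 2-oxabicyclo[2.2.2]octenone), lactone bridge opened, oxirane last; the cyclopentenone comes from the 1,3-dione and the acyl-chain stereocentre from an Evans methylation.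

Key step: step 8

Assumption: whichever catalyst pseudoenantiomer delivers the (1R,4R) lactone is taken, and the nitro and amido groups of the cycloadduct are drawn trans (nitro syn to the ring alkene); these two centres are destroyed later, so their configuration is immaterial.

**Route**

Step 1
Reactants: 1 (R)-4-benzyl-1,3-oxazolidin-2-one; 2 hexanoyl chloride
Product: 3 (R)-4-benzyl-3-hexanoyl-1,3-oxazolidin-2-one
Conditions: n-BuLi, THF, −78 °C; then 2, −78 → 0 °C
Reagents that add atoms: none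
Why: N-acylation of the lithiated oxazolidinone (loading of the Evans auxiliary) should be clean at low temperature.

Step 2
Reactants: 3 (R)-4-benzyl-3-hexanoyl-1,3-oxazolidin-2-one
Product: 4 (R)-4-benzyl-3-[(2R)-2-methylhexanoyl]-1,3-oxazolidin-2-one
Conditions: NaN(SiMe3)2, THF, −78 °C; MeI, −78 °C
Reagents that add atoms: iodomethane, CI
Why: Evans asymmetric alkylation; the chelated Z-sodium enolate should be methylated on the face opposite the benzyl group, which sets the 2R centre of the acyl chain.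

Step 3
Reactants: 4 (R)-4-benzyl-3-[(2R)-2-methylhexanoyl]-1,3-oxazolidin-2-one
Product: 5 (2R)-2-methylhexan-1-ol
Conditions: LiBH4, MeOH (1 equiv), Et2O, 0 °C
Reagents that add atoms: none
Why: reductive cleavage of the N-acyl oxazolidinone with LiBH4 should give the primary alcohol without epimerisation and return the auxiliary.

Step 4
Reactants: 5 (2R)-2-methylhexan-1-ol
Product: 7 ethyl (2E,4R)-2,4-dimethyloct-2-enoate, via (2R)-2-methylhexanal 6 (not isolated)
Conditions: Dess–Martin periodinane, CH2Cl2, 0 °C → rt; then Ph3P=C(Me)CO2Et, rt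
Reagents that add atoms: ethyl 2-(triphenylphosphoranylidene)propanoate, CCOC(=O)C(C)=P(c1ccccc1)(c1ccccc1)c1ccccc1
Why: Dess–Martin oxidation followed in the same flask by Wittig olefination with the stabilised ylide should give the E-trisubstituted enoate and avoids isolating the volatile, epimerisable aldehyde.

Step 5
Reactants: 7 ethyl (2E,4R)-2,4-dimethyloct-2-enoate
Product: 8 (2E,4R)-2,4-dimethyloct-2-enoic acid
Conditions: LiOH, THF/MeOH/H2O, 40 °C; then aq. HCl
Reagents that add atoms: lithium hydroxide, [Li+].[OH-]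
Why: saponification of the ester; the stereocentre is not α to the carbonyl and the trisubstituted alkene should keep its geometry under these mild conditions.

Step 6
Reactants: 9 (E)-N,N-dimethyl-2-nitroethen-1-amine
Product: 10 (Z)-2-nitroethen-1-amine
Conditions: NH3 (7 M in MeOH), rt
Reagents that add atoms: ammonia, N
Why: transamination by addition–elimination at the β-carbon of the push–pull nitroenamine; the primary nitroenamine should adopt the hydrogen-bonded Z form.

Step 7
Reactants: 8 (2E,4R)-2,4-dimethyloct-2-enoic acid; 10 (Z)-2-nitroethen-1-amine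
Product: 12 (2E,4R)-2,4-dimethyl-N-[(Z)-2-nitroethenyl]oct-2-enamide, via (2E,4R)-2,4-dimethyloct-2-enoyl chloride 11 (not isolated)
Conditions: (COCl)2, DMF (cat.), CH2Cl2, 0 °C → rt; concentrate; then 10, pyridine, CH2Cl2, 0 °C → rt
Reagents that add atoms: none
Why: N-acylation of a primary β-aminonitroalkene by an acid chloride that has no α-hydrogen (no ketene pathway) should give the β-acylamino nitroalkene, held Z by the N–H···O2N hydrogen bond.

Step 8
Reactants: 12 (2E,4R)-2,4-dimethyl-N-[(Z)-2-nitroethenyl]oct-2-enamide; 13 3-hydroxy-2H-pyran-2-one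
Product: 14 (2E,4R)-N-[(1R,4R,7S,8S)-4-hydroxy-8-nitro-3-oxo-2-oxabicyclo[2.2.2]oct-5-en-7-yl]-2,4-dimethyloct-2-enamide
Conditions: 1-[3,5-bis(trifluoromethyl)phenyl]-3-(9-deoxy-9-epi-quinidin-9-yl or 9-deoxy-9-epi-quinin-9-yl)thiourea (10 mol %; the pseudoenantiomer that gives the 1R,4R lactone), Et2O, −20 °C
Reagents that add atoms: none
Why: Proposed new method: the quinuclidine nitrogen of the bifunctional catalyst engages the 3-OH of 13 (pyrone oxy-anion, a HOMO-raised diene) while the thiourea binds the nitro group of 12, so that pyrone C6 (ring C1) attacks the amide-bearing alkene carbon (C2) and the nitro-bearing carbon (C3) closes onto pyrone C3 (ring C4) in an asynchronous [4+2], in the limit a vinylogous Michael addition followed by a Henry reaction. The closest known reaction type is the cinchona-amine-catalysed asymmetric Diels–Alder reaction of 3-hydroxy-2-pyrones with electron-poor alkenes to give 2-oxabicyclo[2.2.2]octenones; a β-amido nitroalkene has not been used as the 2π partner. The six-membered carbocycle closes in the [4+2] mode across pyrone C3 and C6 (in the stepwise limit by a 6-exo-trig nitro-aldol), and the lactone bridge of the pyrone stays as the temporary third bridge. C4 and C1 are created together, are fixed relative to each other by the lactone bridge, and their absolute sense is set by the catalyst, which shields one face of the ion-paired pyrone; the centres at C7 and C8 are erased in step 13. Regioselectivity (N-bearing carbon to C1, nitro carbon to C4) is secured by polarity, since the nitro group makes the amide-bearing carbon the electrophilic terminus and the 3-oxido group makes pyrone C6 the nucleophilic terminus. The step also needs ring closure to outrun re-aromatisation of the first-formed adduct to a 6-alkylated hydroxypyrone, which the electrophilic α-keto-lactone carbonyl and the low temperature should favour.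

Step 9
Reactants: 14 (2E,4R)-N-[(1R,4R,7S,8S)-4-hydroxy-8-nitro-3-oxo-2-oxabicyclo[2.2.2]oct-5-en-7-yl]-2,4-dimethyloct-2-enamide
Product: 15 (2E,4R)-2,4-dimethyl-N-[(1R,4R,7S,8S)-8-nitro-3-oxo-4-[(triethylsilyl)oxy]-2-oxabicyclo[2.2.2]oct-5-en-7-yl]oct-2-enamide
Conditions: Et3SiOTf, 2,6-lutidine, CH2Cl2, −78 → −20 °C
Reagents that add atoms: triethylsilyl trifluoromethanesulfonate, CC[Si](CC)(CC)OS(=O)(=O)C(F)(F)F
Why: silyl ether formation at the bridgehead tertiary alcohol with the silyl triflate blocks retro-Henry cleavage of the C3–C4 bond in the basic steps that follow.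

Step 10
Reactants: 15 (2E,4R)-2,4-dimethyl-N-[(1R,4R,7S,8S)-8-nitro-3-oxo-4-[(triethylsilyl)oxy]-2-oxabicyclo[2.2.2]oct-5-en-7-yl]oct-2-enamide
Product: 16 (2E,4R)-N-[(1R,4R,7S,8S)-3-hydroxy-8-nitro-4-[(triethylsilyl)oxy]-2-oxabicyclo[2.2.2]oct-5-en-7-yl]-2,4-dimethyloct-2-enamide (lactol, both C3 epimers)
Conditions: i-Bu2AlH (3 equiv), CH2Cl2, −78 °C; aq. potassium sodium tartrate
Reagents that add atoms: none
Why: partial reduction of the strained bridged lactone to the lactol by i-Bu2AlH at −78 °C; the amide N–H and the nitro α-C–H are deprotonated first and thereby shielded.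

Step 11
Reactants: 16 (2E,4R)-N-[(1R,4R,7S,8S)-3-hydroxy-8-nitro-4-[(triethylsilyl)oxy]-2-oxabicyclo[2.2.2]oct-5-en-7-yl]-2,4-dimethyloct-2-enamide
Product: 17 (2E,4R)-N-[(1S,2R,5S,6S)-5-ethynyl-2-hydroxy-6-nitro-5-[(triethylsilyl)oxy]cyclohex-3-en-1-yl]-2,4-dimethyloct-2-enamide
Conditions: dimethyl (1-diazo-2-oxopropyl)phosphonate, K2CO3, MeOH, 0 °C → rt
Reagents that add atoms: dimethyl (1-diazo-2-oxopropyl)phosphonate, COP(=O)(OC)C(=[N+]=[N-])C(C)=O
Why: Ohira–Bestmann (Seyferth–Gilbert) homologation of the hydroxy aldehyde in equilibrium with the lactol should give the terminal alkyne (C1′≡C2′) and free the C1 hydroxyl; the α-carbon is quaternary and cannot epimerise, and a nitronate formed reversibly is re-protonated on work-up.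

Step 12
Reactants: 17 (2E,4R)-N-[(1S,2R,5S,6S)-5-ethynyl-2-hydroxy-6-nitro-5-[(triethylsilyl)oxy]cyclohex-3-en-1-yl]-2,4-dimethyloct-2-enamide
Product: 18 (2E,4R)-N-[(1S,2R,5S,6S)-2-hydroxy-6-nitro-5-[(E)-2-(tributylstannyl)ethenyl]-5-[(triethylsilyl)oxy]cyclohex-3-en-1-yl]-2,4-dimethyloct-2-enamide
Conditions: Bu3SnH, PdCl2(PPh3)2 (3 mol %), THF, 0 °C → rt
Reagents that add atoms: tributyltin hydride, CCCC[SnH](CCCC)CCCC
Why: palladium-catalysed syn-hydrostannylation of the terminal alkyne should place tin on the distal carbon, away from the fully substituted propargylic centre, and give the E-vinylstannane.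

Step 13
Reactants: 18 (2E,4R)-N-[(1S,2R,5S,6S)-2-hydroxy-6-nitro-5-[(E)-2-(tributylstannyl)ethenyl]-5-[(triethylsilyl)oxy]cyclohex-3-en-1-yl]-2,4-dimethyloct-2-enamide
Product: 20 (2E,4R)-2,4-dimethyl-N-[(3R)-6-oxo-3-[(E)-2-(tributylstannyl)ethenyl]-3-[(triethylsilyl)oxy]cyclohexa-1,4-dien-1-yl]oct-2-enamide, via β-nitro ketone 19 (not isolated)
Conditions: Dess–Martin periodinane, CH2Cl2, 0 °C → rt; then Et3N, 0 °C
Reagents that add atoms: none
Why: Dess–Martin oxidation of the secondary allylic alcohol gives the C1 ketone, whose acidic C2–H then allows E1cB loss of nitrite from C3 with Et3N (nitro as a traceless activating group), which forms the C2=C3 enamide of the cross-conjugated dienone.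

Step 14
Reactants: 20 (2E,4R)-2,4-dimethyl-N-[(3R)-6-oxo-3-[(E)-2-(tributylstannyl)ethenyl]-3-[(triethylsilyl)oxy]cyclohexa-1,4-dien-1-yl]oct-2-enamide
Product: 21 (2E,4R)-N-[(3R)-3-hydroxy-6-oxo-3-[(E)-2-(tributylstannyl)ethenyl]cyclohexa-1,4-dien-1-yl]-2,4-dimethyloct-2-enamide
Conditions: Bu4NF, AcOH (1:1), THF, 0 °C
Reagents that add atoms: none
Why: fluoride-mediated desilylation of the tertiary triethylsilyl ether; buffering with acetic acid should spare the dienone and the vinylstannane.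

Step 15
Reactants: 21 (2E,4R)-N-[(3R)-3-hydroxy-6-oxo-3-[(E)-2-(tributylstannyl)ethenyl]cyclohexa-1,4-dien-1-yl]-2,4-dimethyloct-2-enamide
Product: 22 (2E,4R)-N-[(1S,5R,6R)-5-hydroxy-2-oxo-5-[(E)-2-(tributylstannyl)ethenyl]-7-oxabicyclo[4.1.0]hept-3-en-3-yl]-2,4-dimethyloct-2-enamide
Conditions: t-BuOOH (in decane), BnMe3NOH (10 mol %), THF, −20 → 0 °C
Reagents that add atoms: tert-butyl hydroperoxide, CC(C)(C)OO
Why: Weitz–Scheffer nucleophilic epoxidation; the peroxide should attack the amide-free C5=C6 enone (the C2=C3 enone is deactivated by its α-amido group) on the face of the C4 hydroxyl, which delivers it by hydrogen bonding and so sets C5 and C6 syn to the OH.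

Step 16
Reactants: 23 sulfur trioxide–pyridine complex (pyridinium-1-sulfonate)
Product: 24 potassium (1E,3E)-5-oxopenta-1,3-dien-1-olate (glutaconaldehyde potassium salt)
Conditions: KOH, H2O, −20 °C → rt
Reagents that add atoms: potassium hydroxide, [K+].[OH-]
Why: hydroxide opens the N-sulfonated pyridinium ring (Zincke-type ring opening) to the stable glutaconaldehyde enolate salt.

Step 17
Reactants: 24 potassium (1E,3E)-5-oxopenta-1,3-dien-1-olate
Product: 25 (2E,4E)-5-bromopenta-2,4-dienal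
Conditions: Ph3PBr2, CH2Cl2, 0 °C → rt
Reagents that add atoms: dibromotriphenylphosphorane, BrP(Br)(c1ccccc1)(c1ccccc1)c1ccccc1
Why: the enolate oxygen is activated as an oxyphosphonium ion and replaced by bromide in a vinylogous addition–elimination (vinylogous acid bromide formation), which should give the E,E-bromodienal.

Step 18
Reactants: 25 (2E,4E)-5-bromopenta-2,4-dienal
Product: 26 (2E,4E)-5-bromopenta-2,4-dienoic acid
Conditions: NaClO2, NaH2PO4, 2-methylbut-2-ene, t-BuOH/H2O, 0 °C → rt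
Reagents that add atoms: sodium chlorite, [Na+].[O-]Cl=O
Why: Pinnick oxidation converts the enal into the acid without touching the bromodiene, the alkene scavenger removing hypochlorite.

Step 19
Reactants: 27 cyclopentane-1,3-dione
Product: 28 2-(2-phenylhydrazinylidene)cyclopentane-1,3-dione
Conditions: PhN2BF4, NaOAc, EtOH/H2O, 0 °C
Reagents that add atoms: benzenediazonium tetrafluoroborate, F[B-](F)(F)F.N#[N+]c1ccccc1
Why: azo coupling (Japp–Klingemann type, without cleavage) at the doubly activated C2 of the 1,3-dione installs nitrogen at C2 as the arylhydrazone.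

Step 20
Reactants: 28 2-(2-phenylhydrazinylidene)cyclopentane-1,3-dione
Product: 29 2-amino-3-hydroxycyclopent-2-en-1-one hydrochloride
Conditions: H2 (1 atm), Pd/C, HCl, EtOH, rt
Reagents that add atoms: hydrogen chloride, Cl
Why: hydrogenolysis of the N–N bond should release the aminocyclopentenone as its stable hydrochloride together with aniline hydrochloride.

Step 21
Reactants: 26 (2E,4E)-5-bromopenta-2,4-dienoic acid; 29 2-amino-3-hydroxycyclopent-2-en-1-one hydrochloride
Product: 31 (2E,4E)-5-bromo-N-(2-hydroxy-5-oxocyclopent-1-en-1-yl)penta-2,4-dienamide, via (2E,4E)-5-bromopenta-2,4-dienoyl chloride 30 (not isolated)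
Conditions: (COCl)2, DMF (cat.), CH2Cl2, 0 °C; concentrate; then 29, pyridine, DMF, 0 °C → rt
Reagents that add atoms: none
Why: N-acylation of the amine of the vinylogous acid by the acid chloride; any O-acyl product should transfer its acyl group to nitrogen, which gives the hydrogen-bonded enol amide.

Step 22
Reactants: 22 (2E,4R)-N-[(1S,5R,6R)-5-hydroxy-2-oxo-5-[(E)-2-(tributylstannyl)ethenyl]-7-oxabicyclo[4.1.0]hept-3-en-3-yl]-2,4-dimethyloct-2-enamide; 31 (2E,4E)-5-bromo-N-(2-hydroxy-5-oxocyclopent-1-en-1-yl)penta-2,4-dienamide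
Product: 32 (2E,4R)-N-[(1S,5S,6R)-5-hydroxy-5-[(1E,3E,5E)-7-[(2-hydroxy-5-oxocyclopent-1-en-1-yl)amino]-7-oxohepta-1,3,5-trien-1-yl]-2-oxo-7-oxabicyclo[4.1.0]hept-3-en-3-yl]-2,4-dimethyloct-2-enamide (target)
Conditions: PdCl2(MeCN)2 (5 mol %), DMF, rt, dark
Reagents that add atoms: none
Why: Stille coupling of the E-vinylstannane with the E,E-bromodiene joins C2′ to C3′ with retention of both alkene geometries under neutral, ligand-free conditions that the epoxyquinol and the enol amide should tolerate.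

**Compound list**

1 | (R)-4-benzyl-1,3-oxazolidin-2-one | O=C1N[C@H](Cc2ccccc2)CO1 | starting material
2 | hexanoyl chloride | CCCCCC(Cl)=O | starting material
3 | (R)-4-benzyl-3-hexanoyl-1,3-oxazolidin-2-one | CCCCCC(=O)N1[C@H](Cc2ccccc2)COC1=O | intermediate
4 | (R)-4-benzyl-3-[(2R)-2-methylhexanoyl]-1,3-oxazolidin-2-one | CCCC[C@@H](C)C(=O)N1[C@H](Cc2ccccc2)COC1=O | intermediate
5 | (2R)-2-methylhexan-1-ol | CCCC[C@@H](C)CO | intermediate
6 | (2R)-2-methylhexanal | CCCC[C@@H](C)C=O | intermediate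
7 | ethyl (2E,4R)-2,4-dimethyloct-2-enoate | CCCC[C@@H](C)/C=C(\C)C(=O)OCC | intermediate
8 | (2E,4R)-2,4-dimethyloct-2-enoic acid | CCCC[C@@H](C)/C=C(\C)C(=O)O | intermediate
9 | (E)-N,N-dimethyl-2-nitroethen-1-amine | CN(C)/C=C/[N+](=O)[O-] | starting material
10 | (Z)-2-nitroethen-1-amine | N/C=C\[N+](=O)[O-] | intermediate
11 | (2E,4R)-2,4-dimethyloct-2-enoyl chloride | CCCC[C@@H](C)/C=C(\C)C(Cl)=O | intermediate
12 | (2E,4R)-2,4-dimethyl-N-[(Z)-2-nitroethenyl]oct-2-enamide | CCCC[C@@H](C)/C=C(\C)C(=O)N/C=C\[N+](=O)[O-] | intermediate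
13 | 3-hydroxy-2H-pyran-2-one | O=C1OC=CC=C1O | starting material
14 | (2E,4R)-N-[(1R,4R,7S,8S)-4-hydroxy-8-nitro-3-oxo-2-oxabicyclo[2.2.2]oct-5-en-7-yl]-2,4-dimethyloct-2-enamide | O[C@@]12C=C[C@@H](OC1=O)[C@@H](NC(=O)/C(C)=C/[C@H](C)CCCC)[C@@H]2[N+](=O)[O-] | intermediate
15 | (2E,4R)-2,4-dimethyl-N-[(1R,4R,7S,8S)-8-nitro-3-oxo-4-[(triethylsilyl)oxy]-2-oxabicyclo[2.2.2]oct-5-en-7-yl]oct-2-enamide | CC[Si](CC)(CC)O[C@@]12C=C[C@@H](OC1=O)[C@@H](NC(=O)/C(C)=C/[C@H](C)CCCC)[C@@H]2[N+](=O)[O-] | intermediate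
16 | (2E,4R)-N-[(1R,4R,7S,8S)-3-hydroxy-8-nitro-4-[(triethylsilyl)oxy]-2-oxabicyclo[2.2.2]oct-5-en-7-yl]-2,4-dimethyloct-2-enamide (lactol, both C3 epimers) | CC[Si](CC)(CC)O[C@@]12C=C[C@@H](OC1O)[C@@H](NC(=O)/C(C)=C/[C@H](C)CCCC)[C@@H]2[N+](=O)[O-] | intermediate
17 | (2E,4R)-N-[(1S,2R,5S,6S)-5-ethynyl-2-hydroxy-6-nitro-5-[(triethylsilyl)oxy]cyclohex-3-en-1-yl]-2,4-dimethyloct-2-enamide | C#C[C@@]1(O[Si](CC)(CC)CC)C=C[C@@H](O)[C@@H](NC(=O)/C(C)=C/[C@H](C)CCCC)[C@@H]1[N+](=O)[O-] | intermediate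
18 | (2E,4R)-N-[(1S,2R,5S,6S)-2-hydroxy-6-nitro-5-[(E)-2-(tributylstannyl)ethenyl]-5-[(triethylsilyl)oxy]cyclohex-3-en-1-yl]-2,4-dimethyloct-2-enamide | CCCC[Sn](CCCC)(CCCC)/C=C/[C@@]1(O[Si](CC)(CC)CC)C=C[C@@H](O)[C@@H](NC(=O)/C(C)=C/[C@H](C)CCCC)[C@@H]1[N+](=O)[O-] | intermediate
19 | (2E,4R)-2,4-dimethyl-N-[(1S,5S,6S)-6-nitro-2-oxo-5-[(E)-2-(tributylstannyl)ethenyl]-5-[(triethylsilyl)oxy]cyclohex-3-en-1-yl]oct-2-enamide | CCCC[Sn](CCCC)(CCCC)/C=C/[C@@]1(O[Si](CC)(CC)CC)C=CC(=O)[C@@H](NC(=O)/C(C)=C/[C@H](C)CCCC)[C@@H]1[N+](=O)[O-] | intermediate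
20 | (2E,4R)-2,4-dimethyl-N-[(3R)-6-oxo-3-[(E)-2-(tributylstannyl)ethenyl]-3-[(triethylsilyl)oxy]cyclohexa-1,4-dien-1-yl]oct-2-enamide | CCCC[Sn](CCCC)(CCCC)/C=C/[C@@]1(O[Si](CC)(CC)CC)C=CC(=O)C(NC(=O)/C(C)=C/[C@H](C)CCCC)=C1 | intermediate
21 | (2E,4R)-N-[(3R)-3-hydroxy-6-oxo-3-[(E)-2-(tributylstannyl)ethenyl]cyclohexa-1,4-dien-1-yl]-2,4-dimethyloct-2-enamide | CCCC[Sn](CCCC)(CCCC)/C=C/[C@@]1(O)C=CC(=O)C(NC(=O)/C(C)=C/[C@H](C)CCCC)=C1 | intermediate
22 | (2E,4R)-N-[(1S,5R,6R)-5-hydroxy-2-oxo-5-[(E)-2-(tributylstannyl)ethenyl]-7-oxabicyclo[4.1.0]hept-3-en-3-yl]-2,4-dimethyloct-2-enamide | CCCC[Sn](CCCC)(CCCC)/C=C/[C@@]1(O)[C@@H]2O[C@@H]2C(=O)C(NC(=O)/C(C)=C/[C@H](C)CCCC)=C1 | intermediate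
23 | sulfur trioxide–pyridine complex (pyridinium-1-sulfonate) | [O-]S(=O)(=O)[n+]1ccccc1 | starting material
24 | potassium (1E,3E)-5-oxopenta-1,3-dien-1-olate | [K+].[O-]/C=C/C=C/C=O | intermediate
25 | (2E,4E)-5-bromopenta-2,4-dienal | Br/C=C/C=C/C=O | intermediate
26 | (2E,4E)-5-bromopenta-2,4-dienoic acid | Br/C=C/C=C/C(=O)O | intermediate
27 | cyclopentane-1,3-dione | O=C1CCC(=O)C1 | starting material
28 | 2-(2-phenylhydrazinylidene)cyclopentane-1,3-dione | O=C1CCC(=O)C1=NNc1ccccc1 | intermediate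
29 | 2-amino-3-hydroxycyclopent-2-en-1-one hydrochloride | Cl.NC1=C(O)CCC1=O | intermediate
30 | (2E,4E)-5-bromopenta-2,4-dienoyl chloride | Br/C=C/C=C/C(Cl)=O | intermediate
31 | (2E,4E)-5-bromo-N-(2-hydroxy-5-oxocyclopent-1-en-1-yl)penta-2,4-dienamide | Br/C=C/C=C/C(=O)NC1=C(O)CCC1=O | intermediate
32 | (2E,4R)-N-[(1S,5S,6R)-5-hydroxy-5-[(1E,3E,5E)-7-[(2-hydroxy-5-oxocyclopent-1-en-1-yl)amino]-7-oxohepta-1,3,5-trien-1-yl]-2-oxo-7-oxabicyclo[4.1.0]hept-3-en-3-yl]-2,4-dimethyloct-2-enamide | CCCC[C@@H](C)/C=C(\C)C(=O)NC1=C[C@@](O)(/C=C/C=C/C=C/C(=O)NC2=C(O)CCC2=O)[C@@H]2O[C@@H]2C1=O | target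

**Step count and risks**

Total step count: 22. Longest linear sequence: 15 steps (steps 1–5, 7–15 and 22).

Steps most likely to fail:

1. Step 8 (Proposed new method). The first C–C bond may form without ring closure, the adduct re-aromatising to a 6-alkylated hydroxypyrone. The hydrogen-bonded, N–H-acidic nitroenamide may also be too weak an acceptor, or the catalyst may discriminate the faces poorly. The fallback uses known chemistry, sets out from 11 and comes back to the route at 22, so that it bypasses steps 8–15. Acid chloride 11 acylates 2,5-dimethoxyaniline (pyridine, CH2Cl2) to give the anilide (2E,4R)-N-(2,5-dimethoxyphenyl)-2,4-dimethyloct-2-enamide F1. Oxidation with PhI(OAc)2 in MeOH gives the quinone monoketal (2E,4R)-N-(6,6-dimethoxy-3-oxocyclohexa-1,4-dien-1-yl)-2,4-dimethyloct-2-enamide F2. Phase-transfer Weitz–Scheffer epoxidation (t-BuOOH, aq. NaOH, toluene, N-benzylcinchonidinium chloride or its cinchoninium pseudoenantiomer) gives the epoxy ketal (2E,4R)-N-[(1R,6S)-5,5-dimethoxy-2-oxo-7-oxabicyclo[4.1.0]hept-3-en-4-yl]-2,4-dimethyloct-2-enamide F3. (E)-2-(Tributylstannyl)vinyllithium, made from (E)-1,2-bis(tributylstannyl)ethene and n-BuLi, adds to the ketone anti to the oxirane and gives the carbinol (2E,4R)-N-[(1R,2R,6S)-2-hydroxy-5,5-dimethoxy-2-[(E)-2-(tributylstannyl)ethenyl]-7-oxabicyclo[4.1.0]hept-3-en-4-yl]-2,4-dimethyloct-2-enamide F4. Ketal hydrolysis (pyridinium p-toluenesulfonate, acetone/H2O) then gives 22.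

2. Step 15. Hydrogen-bond delivery may be overridden, so that the peroxide enters anti to the hydroxyl, and the free quinol may degrade under base (aromatisation, loss of tin). The fallback sets out from 20 and comes back at 22. The silyl ether 20 is epoxidised before deprotection under catalyst control (t-BuOOH, aq. NaOH, toluene, the cinchona-derived quaternary ammonium salt matched to C4), which removes the alkoxide pathway and lets the reagent choose the face. This gives the silyl-protected epoxide (2E,4R)-2,4-dimethyl-N-[(1S,5R,6R)-2-oxo-5-[(E)-2-(tributylstannyl)ethenyl]-5-[(triethylsilyl)oxy]-7-oxabicyclo[4.1.0]hept-3-en-3-yl]oct-2-enamide F5, which is desilylated (Bu4NF/AcOH, THF, 0 °C) to 22.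

3. Step 7. The ambident, weakly nucleophilic nitroenamine may be acylated on carbon or not at all. The fallback sets out from 11 and comes back at 12, and it builds the N–C bond first and introduces the nitro group last. Acid chloride 11 with NH3 gives the primary amide (2E,4R)-2,4-dimethyloct-2-enamide F6. Vinyl transfer from butyl vinyl ether (Pd(OCOCF3)2, 4,7-diphenyl-1,10-phenanthroline, air) gives the enamide (2E,4R)-N-ethenyl-2,4-dimethyloct-2-enamide F7. β-Nitration of the enamide (t-BuONO, TEMPO) then gives 12, which should settle in the hydrogen-bonded Z form.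

**Further compounds**

F1 | step 8 | (2E,4R)-N-(2,5-dimethoxyphenyl)-2,4-dimethyloct-2-enamide | COc1ccc(OC)c(NC(=O)/C(C)=C/[C@H](C)CCCC)c1
F2 | step 8 | (2E,4R)-N-(6,6-dimethoxy-3-oxocyclohexa-1,4-dien-1-yl)-2,4-dimethyloct-2-enamide | COC1(OC)C=CC(=O)C=C1NC(=O)/C(C)=C/[C@H](C)CCCC
F3 | step 8 | (2E,4R)-N-[(1R,6S)-5,5-dimethoxy-2-oxo-7-oxabicyclo[4.1.0]hept-3-en-4-yl]-2,4-dimethyloct-2-enamide | O=C1C=C(NC(=O)/C(C)=C/[C@H](C)CCCC)C(OC)(OC)[C@H]2O[C@@H]12
F4 | step 8 | (2E,4R)-N-[(1R,2R,6S)-2-hydroxy-5,5-dimethoxy-2-[(E)-2-(tributylstannyl)ethenyl]-7-oxabicyclo[4.1.0]hept-3-en-4-yl]-2,4-dimethyloct-2-enamide | CCCC[Sn](CCCC)(CCCC)/C=C/[C@]1(O)C=C(NC(=O)/C(C)=C/[C@H](C)CCCC)C(OC)(OC)[C@H]2O[C@@H]12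
F5 | step 15 | (2E,4R)-2,4-dimethyl-N-[(1S,5R,6R)-2-oxo-5-[(E)-2-(tributylstannyl)ethenyl]-5-[(triethylsilyl)oxy]-7-oxabicyclo[4.1.0]hept-3-en-3-yl]oct-2-enamide | CCCC[Sn](CCCC)(CCCC)/C=C/[C@@]1(O[Si](CC)(CC)CC)[C@@H]2O[C@@H]2C(=O)C(NC(=O)/C(C)=C/[C@H](C)CCCC)=C1
F6 | step 7 | (2E,4R)-2,4-dimethyloct-2-enamide | CCCC[C@@H](C)/C=C(\C)C(N)=O
F7 | step 7 | (2E,4R)-N-ethenyl-2,4-dimethyloct-2-enamide | CCCC[C@@H](C)/C=C(\C)C(=O)NC=C
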